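Like a neighbouring run at another bath temperature, these flasks carry one charge and differ in their temperature.

| flask | G | Q | temperature | time |
|---|---|---|---|---|
| ochre | 2.5 M | 200 mM (held) | 20 °C | 80 min |
| red | 2.5 M | 200 mM (held) | −10 °C | 80 min |
| green | 2.5 M | 200 mM (held) | 35 °C | 80 min |
| amber | 2.5 M | 200 mM (held) | 5 °C | 80 min |

    G + X → L + D (k1 = 0.0058 M⁻¹ s⁻¹, Ea1 = 53.0 kJ mol⁻¹)
    Q ⇌ X, rate k2*(csat - [X]) (k2 = 0.060 s⁻¹, csat = 200 mM)
    L + D → L.D (k3 = 8.7 × 10⁻⁵ M⁻¹ s⁻¹, Ea3 = 83.0 kJ mol⁻¹)
    (constants at 35 °C)

- at the start none of X is dissolved
- at 35 °C the constants are as listed, elsewhere as the activation energies make them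

- which flask leads in amount of L, in percent of the G charged ("all alike" within 1.5 percentage points) (ochre / red / green / amber / all alike)
- how much L is there at the end, in percent of the G charged: ochre
- how much L is there at the end, in percent of the G charged: red
- how much L is there at the end, in percent of the G charged: green
- how much L is there at the end, in percent of the G charged: amber

1. Transfer of Q into X, at 0.060 s⁻¹, runs faster than uptake by a full charge of G even in green, at 0.0145 s⁻¹. So [X] is taken as 200 mM, and G falls in a pseudo-first-order way with constant p, the first-step constant times [X]. This gives 0.0696 min⁻¹ in green and 0.0242 min⁻¹ in ochre. The converted share c is one minus the exponential of −p times the time: 99.6 % in green, 85.5 % in ochre, 45.0 % in amber and 15.0 % in red.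

2. L and D form in pairs and leave in pairs, so [L] = [D], and the loss to L.D goes with the square of [L]. The loss is reckoned as a correction. Let τ be the run time weighted by the square of c as it grows: 58.6 min in green, 29.5 min in ochre. The loss constant times 2.5 M times τ gives 0.764 in green and 0.0733 in ochre. This is the loss number w. The loss eases as [L] falls, so the share of L is taken as c times c over c + w: 56.4 % in green, 78.8 % in ochre.

3. Turned round: green is reckoned to convert more than ochre, and to pass ochre's reckoned L by the same formula it needs a loss number under 0.264. Its own stands 2.89 times higher. By this reckoning, with ochre held as reckoned, the loss constant in green would have to fall below 3.00 × 10⁻⁵ M⁻¹ s⁻¹ from 8.7 × 10⁻⁵ M⁻¹ s⁻¹ for the order to turn.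

4. Red and amber are reckoned to convert less than ochre's reckoned L, and L can't exceed the G converted.

The forecast gives ochre as leader, with 78 % for ochre, 14.8 % for red, 57 % for green and 44 % for amber: “the 20 °C flask, nearly converted with little loss, comes out ahead”.

The simulation puts ochre ahead with 78.0 % of L, against 14.8 % in red, 57.9 % in green and 44.0 % in amber. Green at 80.0 min held 41.6 % as L.D, and its loss number of 0.764 lies above the 0.264 reckoned for a lead. The repeat of red at 15 °C reckons to c of 73.4 %, with p of 0.0166 min⁻¹, a loss number of 0.0267 and L of 70.8 %. That flask held 69.7 % of L and 2.43 % of L.D.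

The rate constants are those of an exercise; the flask was simulated.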